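# Proposed total synthesis of the target (17)

## Analysis of the target

The target (17) is a drimane, a trans-fused decalin. Ring A (C1–C5, C10) is a cyclohexane with the C4 gem-dimethyl group and an equatorial 1β-acetoxy group. Ring B (C5–C10) is a cyclohexene (C7=C8) that carries the 6α-acetoxy group, the C12 enal on C8, and at C9 a tertiary α-hydroxyl with the C11 aldehyde β.

There are five stereocenters: C1 (R), C5 (S), C6 (S), C9 (S) and C10 (R). The quaternary C10 (methyl β) is surrounded by C1 (oxygen cis to the methyl), C5 (hydrogen trans to it) and C9 (hydroxyl trans to it).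

The feature this plan is built on is the unit O–C6–C7=C8–C9–O in ring B. The two C–O bonds sit 1,4 across the double bond and both lie on the α face. That is the pattern left when a 6,9-epidioxide bridge on a C6=C7–C8=C9 diene is cut at the O–O bond.

Sensitive groups are the ene-1,4-dialdehyde (lactol, hydrate and α-ketol chemistry; C6–H is vinylogously acidic), the allylic acetate and the tertiary allylic alcohol. The synthesis is hard for four reasons:
- the C1 oxygen sits on a methylene next to quaternary C10, out of reach of any relay from ring B;
- the equatorial 6α-oxygen is the epimer that hydride reduction of a 6-ketone does not give;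
- C9 and C10 are adjacent fully substituted carbons;
- the aldehydes must appear last.

## Retrosynthetic reasoning

**17 ⇒ 16.** The two aldehydes are taken back to primary alcohols. Both C11 and C12 are then at one robust oxidation level for the whole route, and the sensitive dialdehyde is made in the last step by one double oxidation that cannot touch the tertiary C9 hydroxyl.

**16 ⇒ 15 ⇒ 14.** The acetates go on while C11 and C12 are silylated. In 14 the only free hydroxyls are the secondary ones at C1 and C6 (to be acetylated) and the tertiary one at C9 (to stay free), so no selectivity problem arises.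

**14 ⇒ 13 ⇒ 12 (key disconnection).** Both C–O bonds of ring B (C6–O and C9–O) are cut in one stroke: diol 14 comes from epidioxide 13, which comes from diene 12 by a [4+2] photooxygenation. The cut is made here because the two oxygens are cis and 1,4 across C7=C8. One cycloaddition sets C6 and C9 together, places the double bond, and needs only the C10 methyl as control element. The forward step must add from the α face and must win over ene-type oxidation. In 13, ring A is trans-fused across the C5–C10 bridge of the peroxide bicycle, so the adduct is strained; O–O cleavage in the same flask releases that strain.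

**12 ⇒ 11 ⇒ 10.** The electron-rich diene diol is the reduced form of dienoate 10. The hydride reduction also removes the C1 pivalate, so the C1 hydroxyl is free when needed and costs no deprotection step. The two primary hydroxyls are then silylated selectively.

**10 ⇒ 9.** The conjugated 6,8-diene is the prototropic isomer of the skipped 5,8-diene 9. Moving one hydrogen from C7 to C5 creates the diene for the key step and sets C5 (5α-H, trans fusion) under equilibrium control.

**9 ⇒ 7 + 8.** Ring B is opened at C9–C10 and C7–C8 (Diels–Alder). This is the only cut that makes the quaternary C10 and brings in C11 and C12, both already oxidized, in one step from an eleven-carbon diene and the four-carbon diester 8. The C1 stereocenter of 7 has to steer the dienophile to the face anti to its oxygen so that the C10 methyl ends up cis to O1.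

**7 ⇒ 6 ⇒ 5.** The single stereocenter of the diene (C1) comes from a catalytic enantioselective reduction of dienone 5. It is the only step in the route that introduces absolute configuration; C10, C5, C6 and C9 are all relayed from it.

**5 ⇒ 3 ⇒ 1.** Dienone 5 is a 1,3-transposed vinylogous ester. It goes back to 3 (vinyl addition and transposition) and then to 1 by double α′-methylation, which installs the future C4 gem-dimethyl group.

## Alternatives that were turned down

**Alternative 1:** the textbook chiral-pool route. No skeletal bond is cut; the C–O bonds at C1, C6 and C9 are disconnected from a ready-made drimane, drim-7-ene-11,12-diol A2, which is a few known operations from the commercial lactone (+)-sclareolide A1. The forward key steps would be enolate hydroxylation at C9, allylic oxidation at C6 and a C–H oxidation at C1. It was turned down for three reasons: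
- C1 of A1 and A2 is an unactivated methylene, shielded by the C10 methyl and separated from every functional group by a quaternary carbon. Undirected C–H oxidation of this skeleton prefers the remote C2 and C3 positions, and no directing group reaches C1 through a reasonable ring size.
- The usual way to a C6 oxygen passes through a 6-ketone. Hydride enters from the open α face and gives the axial 6β-alcohol, so the target would need an inversion at a hindered allylic center.
- Each oxygen costs its own sequence, which makes this longer than the whole present route.

**Alternative 2:** Robinson annulation in the Wieland–Miescher manner. Ring B is cut at C9–C10 (Michael addition) and C5–C6 (aldol condensation). The forward key step is an amine-catalysed enantioselective aldol condensation of triketone A3 to enedione A4 (Hajos–Parrish type), which sets C10 and keeps a ketone at C1. It was turned down for two reasons: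
- In A3 the aldol has to attack the carbonyl flanked by the gem-dimethyl carbon (future C5) and spare the unhindered one (future C1). The intrinsic preference is the reverse and would place the gem-dimethyl group next to the surviving ketone.
- A4 has no C11 and no C12, has oxygen at C7 where the target has none, and has none at C6 and C9. More than ten further steps and a separate solution for the trans ring fusion would follow.

**Alternative 3:** 6π-electrocyclization. Only C9–C10 is cut and ring B is opened to a triene. The commercial C13 ketone A5 already holds ring A, the C1 oxygen, C6–C8 and C12. Olefination and light-induced E→Z isomerization of C6=C7 would give trienoate A6; thermal disrotatory closure would give bicyclic diene A7. It was turned down for three reasons: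
- The C10 terminus is tetrasubstituted and its methyl points into the triene, which retards the closure. The [1,5]-hydrogen shift from that methyl to C7 needs the same cisoid geometry and should win.
- A7 is a racemic 5,7-diene with C12 still a methyl and only one ester. Diene transposition, C12 oxidation and a source of absolute configuration all remain.
- Photooxygenation of the 5,7-diene would put oxygen on C5 and C8, not on C6 and C9.

Key step: step 9

## Route

Remark (assumption): 1 is taken as a catalogue chemical. Drimane numbering is used for all bicyclic compounds (decalin C1–C10, C11 on C9, C12 on C8, gem-dimethyl on C4, methyl on C10); α is the face opposite to the C10 methyl group.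

Step 1
Reactants: 1 3-ethoxy-2-methylcyclohex-2-en-1-one
Product: 3 3-ethoxy-2,6,6-trimethylcyclohex-2-en-1-one, via 3-ethoxy-2,6-dimethylcyclohex-2-en-1-one 2 (not isolated)
Conditions: LiN(i-Pr)2 (1.1 equiv), THF, −78 °C; MeI; then LiN(i-Pr)2 (1.2 equiv), −78 °C; MeI, DMPU, −78 → 0 °C
Reagents that add atoms: iodomethane, CI
Why: Stork–Danheiser α′-alkylation: kinetic deprotonation of the vinylogous ester is possible only at C6, so two cycles in one flask install the future C4 gem-dimethyl group; no stereocenter remains.

Step 2
Reactants: 3 3-ethoxy-2,6,6-trimethylcyclohex-2-en-1-one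
Product: 5 2,4,4-trimethyl-3-vinylcyclohex-2-en-1-one, via 3-ethoxy-2,6,6-trimethyl-1-vinylcyclohex-2-en-1-ol 4 (not isolated)
Conditions: CH2=CHMgBr (2 equiv), THF, 0 → 25 °C; then 1 M HCl, 25 °C
Reagents that add atoms: vinylmagnesium bromide, C=C[Mg]Br; water, O
Why: 1,2-addition of the Grignard reagent to the vinylogous ester carbonyl, then acid hydrolysis and dehydration (Stork–Danheiser transposition) should give the dienone; the diene C10=C5–C6=C7 now stands next to the C1 carbonyl.

Step 3
Reactants: 5 2,4,4-trimethyl-3-vinylcyclohex-2-en-1-one
Product: 6 (R)-2,4,4-trimethyl-3-vinylcyclohex-2-en-1-ol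
Conditions: (S)-1-methyl-3,3-diphenyltetrahydro-1H,3H-pyrrolo[1,2-c][1,3,2]oxazaborole [(S)-Me-CBS] (0.2 equiv), catecholborane (1.5 equiv), toluene, −78 °C; MeOH, then aq. NaOH wash
Reagents that add atoms: none
Why: Corey–Bakshi–Shibata reduction; the 2-methylalkenyl arm is the large group and the ring CH2 the small one, so the (S)-catalyst should give the (R)-alcohol (C1 of the target) by the usual model. Catecholborane at −78 °C reduces only the carbonyl and leaves the vinyl group alone.

Step 4
Reactants: 6 (R)-2,4,4-trimethyl-3-vinylcyclohex-2-en-1-ol
Product: 7 (R)-2,4,4-trimethyl-3-vinylcyclohex-2-en-1-yl pivalate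
Conditions: t-BuCOCl (1.5 equiv), pyridine, 4-(dimethylamino)pyridine (0.1 equiv), CH2Cl2, 0 → 25 °C
Reagents that add atoms: pivaloyl chloride, CC(C)(C)C(=O)Cl
Why: Acylation of the allylic alcohol; the bulky ester is the steering group for step 5, tolerates heat and amidine base, and is removed without a step of its own in step 7.

Step 5
Reactants: 7 (R)-2,4,4-trimethyl-3-vinylcyclohex-2-en-1-yl pivalate; 8 dimethyl but-2-ynedioate
Product: 9 dimethyl (1R,10S)-1-(pivaloyloxy)drima-5,8-diene-11,12-dioate (pivaloyloxy cis to the C10 methyl)
Conditions: 8 (1.5 equiv), 2,6-di-tert-butyl-4-methylphenol (cat.), toluene, 110 °C, sealed tube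
Reagents that add atoms: none
Why: Thermal Diels–Alder reaction of the semicyclic diene with the acetylenic diester forms C9–C10 and C7–C8, closes ring B and creates the quaternary C10 with C11 and C12 attached. A(1,2) strain with the C10 methyl holds the C1 pivaloyloxy group pseudoaxial, so the dienophile should bond to C10 from the opposite face and the methyl ends up cis to O1.

Step 6
Reactants: 9 dimethyl (1R,10S)-1-(pivaloyloxy)drima-5,8-diene-11,12-dioate
Product: 10 dimethyl (1R,5S,10S)-1β-(pivaloyloxy)drima-6,8-diene-11,12-dioate (5α-H)
Conditions: 1,8-diazabicyclo[5.4.0]undec-7-ene (0.5 equiv), THF, 25 → 60 °C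
Reagents that add atoms: none
Why: Base-mediated prototropic shift: deprotonation at the doubly allylic C7 (γ to the C11 ester) gives an extended enolate that is reprotonated at C5 to the fully conjugated dienoate. The step is reversible, so C5 should settle as the trans-fused 5α-H isomer, with the proton anti to the C10 methyl.

Step 7
Reactants: 10 dimethyl (1R,5S,10S)-1β-(pivaloyloxy)drima-6,8-diene-11,12-dioate
Product: 11 drima-6,8-diene-1β,11,12-triol
Conditions: i-Bu2AlH (8 equiv), CH2Cl2, −78 → 0 °C; aq. KNaC4H4O6 work-up
Reagents that add atoms: none
Why: The aluminium hydride reduces both conjugated esters by 1,2-addition to the allylic alcohols and cleaves the pivalate in the same operation; no stereocenter is touched.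

Step 8
Reactants: 11 drima-6,8-diene-1β,11,12-triol
Product: 12 11,12-bis(tert-butyldimethylsilyloxy)drima-6,8-dien-1β-ol
Conditions: t-BuMe2SiCl (2.2 equiv), imidazole, DMF, 0 °C
Reagents that add atoms: tert-butyldimethylsilyl chloride, CC(C)(C)[Si](C)(C)Cl
Why: Silylation is much faster at the two primary allylic hydroxyls than at the secondary C1 hydroxyl next to quaternary C10, so the bis-silyl ether should form selectively; the diene stays electron-rich for step 9.

Step 9
Reactants: 12 11,12-bis(tert-butyldimethylsilyloxy)drima-6,8-dien-1β-ol
Product: 14 11,12-bis(tert-butyldimethylsilyloxy)drim-7-ene-1β,6α,9α-triol, via 11,12-bis(tert-butyldimethylsilyloxy)-6α,9α-epidioxydrim-7-en-1β-ol 13 (not isolated)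
Conditions: O2 (1 atm), 5,10,15,20-tetraphenylporphyrin (1 mol %), visible light, CH2Cl2, −78 °C; then thiourea (2 equiv), MeOH, −78 → 25 °C
Reagents that add atoms: dioxygen, O=O
Why: Triplet-excited tetraphenylporphyrin passes its energy to O2, and the singlet oxygen formed adds suprafacially across C6 and C9 of the s-cis-locked diene in a [4+2] cycloaddition; the closest known reaction type is the dye-sensitized photooxygenation of homoannular terpenoid and steroid ring dienes to 1,4-epidioxides. The six-membered 1,2-dioxine ring closes in one concerted step with both C–O bonds on the same face, which turns ring B into a 2,3-dioxabicyclo[2.2.2]oct-5-ene with C7=C8 as the remaining double bond. C6 and C9 are set together by the face of attack: the axial C10 methyl, backed by the β methyl on C4, covers the β face, while the α face carries only the axial C5–H, so the bridge should form α; C1, C5 and C10 are not touched. The step needs [4+2] to win over ene-type hydroperoxidation; the fixed cisoid geometry, the electron-rich tetrasubstituted terminus and the low temperature favour cycloaddition, and the allylic C–H bonds next to the silyloxy groups are deactivated for hydrogen abstraction. Because ring A is trans-fused across the C5–C10 bridge of the new bicycle, 13 is strained and is not isolated; thiourea cuts the weak O–O bond in the same flask, releases the strain and leaves both C–O bonds as the cis-6α,9α-diol. Acid and base are kept out so that the peroxide does not fragment to a hydroxy enone.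

Step 10
Reactants: 14 11,12-bis(tert-butyldimethylsilyloxy)drim-7-ene-1β,6α,9α-triol
Product: 15 1β,6α-diacetoxy-11,12-bis(tert-butyldimethylsilyloxy)drim-7-en-9α-ol
Conditions: Ac2O (4 equiv), pyridine, 4-(dimethylamino)pyridine (0.1 equiv), CH2Cl2, 0 → 25 °C
Reagents that add atoms: acetic anhydride, CC(=O)OC(C)=O
Why: Acetylation under nucleophilic catalysis esterifies the two secondary hydroxyls at C1 and C6; the tertiary C9 hydroxyl, flanked by C10 and a silyloxymethyl group, should stay free.

Step 11
Reactants: 15 1β,6α-diacetoxy-11,12-bis(tert-butyldimethylsilyloxy)drim-7-en-9α-ol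
Product: 16 1β,6α-diacetoxydrim-7-ene-9α,11,12-triol
Conditions: HF·pyridine, pyridine, THF, 0 → 25 °C
Reagents that add atoms: none
Why: Fluoride cleaves both primary silyl ethers under buffered conditions that leave the acetates and the tertiary allylic alcohol intact and do not promote acyl migration.

Step 12
Reactants: 16 1β,6α-diacetoxydrim-7-ene-9α,11,12-triol
Product: 17 (1R,5S,6S,9S,10R)-1β,6α-diacetoxy-9α-hydroxydrim-7-ene-11,12-dial
Conditions: (COCl)2 (4 equiv), DMSO (8 equiv), CH2Cl2, −78 °C; then Et3N (10 equiv), −78 → −20 °C
Reagents that add atoms: none
Why: Swern oxidation: both primary hydroxyls are converted to alkoxysulfonium ions at −78 °C before base is added, so they are oxidized together and no lactol or lactone can form from a hydroxy aldehyde. The tertiary alcohol is inert and C9 has no hydrogen to lose.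

## Compound list

1 | 3-ethoxy-2-methylcyclohex-2-en-1-one | CCOC1=C(C)C(=O)CCC1 | starting material
2 | 3-ethoxy-2,6-dimethylcyclohex-2-en-1-one (racemic) | CCOC1=C(C)C(=O)C(C)CC1 | intermediate
3 | 3-ethoxy-2,6,6-trimethylcyclohex-2-en-1-one | CCOC1=C(C)C(=O)C(C)(C)CC1 | intermediate
4 | 3-ethoxy-2,6,6-trimethyl-1-vinylcyclohex-2-en-1-ol (racemic, formed as its magnesium alkoxide) | CCOC1=C(C)C(O)(C=C)C(C)(C)CC1 | intermediate
5 | 2,4,4-trimethyl-3-vinylcyclohex-2-en-1-one | C=CC1=C(C)C(=O)CCC1(C)C | intermediate
6 | (R)-2,4,4-trimethyl-3-vinylcyclohex-2-en-1-ol | C=CC1=C(C)[C@H](O)CCC1(C)C | intermediate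
7 | (R)-2,4,4-trimethyl-3-vinylcyclohex-2-en-1-yl pivalate | C=CC1=C(C)[C@H](OC(=O)C(C)(C)C)CCC1(C)C | intermediate
8 | dimethyl but-2-ynedioate | COC(=O)C#CC(=O)OC | starting material
9 | dimethyl (1R,10S)-1-(pivaloyloxy)drima-5,8-diene-11,12-dioate | C1=C2C(C)(C)CC[C@@H](OC(=O)C(C)(C)C)[C@]2(C)C(C(=O)OC)=C(C(=O)OC)C1 | intermediate
10 | dimethyl (1R,5S,10S)-1β-(pivaloyloxy)drima-6,8-diene-11,12-dioate | C1=CC(C(=O)OC)=C(C(=O)OC)[C@@]2(C)[C@H](OC(=O)C(C)(C)C)CCC(C)(C)[C@H]12 | intermediate
11 | drima-6,8-diene-1β,11,12-triol (5α-H) | C1=CC(CO)=C(CO)[C@@]2(C)[C@H](O)CCC(C)(C)[C@H]12 | intermediate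
12 | 11,12-bis(tert-butyldimethylsilyloxy)drima-6,8-dien-1β-ol | C1=CC(CO[Si](C)(C)C(C)(C)C)=C(CO[Si](C)(C)C(C)(C)C)[C@@]2(C)[C@H](O)CCC(C)(C)[C@H]12 | intermediate
13 | 11,12-bis(tert-butyldimethylsilyloxy)-6α,9α-epidioxydrim-7-en-1β-ol | O3[C@H]1C=C(CO[Si](C)(C)C(C)(C)C)[C@](O3)(CO[Si](C)(C)C(C)(C)C)[C@@]2(C)[C@H](O)CCC(C)(C)[C@H]12 | intermediate
14 | 11,12-bis(tert-butyldimethylsilyloxy)drim-7-ene-1β,6α,9α-triol | O[C@H]1C=C(CO[Si](C)(C)C(C)(C)C)[C@](O)(CO[Si](C)(C)C(C)(C)C)[C@@]2(C)[C@H](O)CCC(C)(C)[C@H]12 | intermediate
15 | 1β,6α-diacetoxy-11,12-bis(tert-butyldimethylsilyloxy)drim-7-en-9α-ol | CC(=O)O[C@H]1C=C(CO[Si](C)(C)C(C)(C)C)[C@](O)(CO[Si](C)(C)C(C)(C)C)[C@@]2(C)[C@H](OC(C)=O)CCC(C)(C)[C@H]12 | intermediate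
16 | 1β,6α-diacetoxydrim-7-ene-9α,11,12-triol | CC(=O)O[C@H]1C=C(CO)[C@](O)(CO)[C@@]2(C)[C@H](OC(C)=O)CCC(C)(C)[C@H]12 | intermediate
17 | (1R,5S,6S,9S,10R)-1β,6α-diacetoxy-9α-hydroxydrim-7-ene-11,12-dial | CC(=O)O[C@H]1C=C(C=O)[C@](O)(C=O)[C@@]2(C)[C@H](OC(C)=O)CCC(C)(C)[C@H]12 | target

## Step count and least certain steps

Total step count: 12. Longest linear sequence: 12 steps (1 → 17); 8 is bought.

**Step 9 (key step).** Ene-type hydroperoxidation (hydrogen abstraction from C5–H or from the silyloxymethyl groups) may compete with the cycloaddition. The reason is that the cycloadduct carries ring A trans-fused across its C5–C10 bridge, so the [4+2] pathway is less favourable than for an unconstrained cyclohexadiene. Incomplete α-face selectivity and fragmentation of the peroxide before reduction are lesser risks.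

**Step 6.** The prototropic equilibrium may favour reprotonation at C9 instead of C5, because an sp3 C9 relieves the contact between C11 and the C1 ester, and some cis ring fusion may form.

**Step 5.** Facial discrimination may be insufficient if the pivaloyloxy group is not held pseudoaxial, and the cycloaddition at the tetrasubstituted terminus C10 may be slow enough for a [1,5]-hydrogen shift of the diene to compete.

**Step 3.** Enantioselectivity may be insufficient because the two flanks of the carbonyl differ only moderately in size.

The fallback is a resolution; it sets out from 5 and comes back at 6. Luche reduction (NaBH4, CeCl3·7H2O, MeOH) gives racemic 2,4,4-trimethyl-3-vinylcyclohex-2-en-1-ol F1. Candida antarctica lipase B with vinyl acetate acylates the (R)-enantiomer to (R)-2,4,4-trimethyl-3-vinylcyclohex-2-en-1-yl acetate F2, which is separated from the unreacted (S)-alcohol. Methanolysis (K2CO3, MeOH) gives 6.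

## Further compounds

F1 | step 3 | racemic 2,4,4-trimethyl-3-vinylcyclohex-2-en-1-ol | C=CC1=C(C)C(O)CCC1(C)C
F2 | step 3 | (R)-2,4,4-trimethyl-3-vinylcyclohex-2-en-1-yl acetate | C=CC1=C(C)[C@H](OC(C)=O)CCC1(C)C
A1 | alternative 1 | (+)-sclareolide | C1C[C@@](C)(OC(=O)C3)[C@H]3[C@@]2(C)CCCC(C)(C)[C@H]12
A2 | alternative 1 | drim-7-ene-11,12-diol | C1C=C(CO)[C@H](CO)[C@@]2(C)CCCC(C)(C)[C@H]12
A3 | alternative 2 | 2,4,4-trimethyl-2-(3-oxobutyl)cyclohexane-1,3-dione (racemic) | CC(=O)CCC1(C)C(=O)CCC(C)(C)C1=O
A4 | alternative 2 | (R)-4,4,8a-trimethyl-3,4,8,8a-tetrahydronaphthalene-1,6(2H,7H)-dione | O=C1CCC(C)(C)C2=CC(=O)CC[C@@]12C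
A5 | alternative 3 | (E)-4-(2,6,6-trimethyl-3-oxocyclohex-1-en-1-yl)but-3-en-2-one | CC(=O)/C=C/C1=C(C)C(=O)CCC1(C)C
A6 | alternative 3 | ethyl (2E,4Z)-3-methyl-5-(2,6,6-trimethyl-3-oxocyclohex-1-en-1-yl)penta-2,4-dienoate | CCOC(=O)/C=C(C)/C=C\C1=C(C)C(=O)CCC1(C)C
A7 | alternative 3 | ethyl 1-oxodrima-5,7-dien-11-oate (racemic, 9-H cis to the C10 methyl; one enantiomer drawn) | CCOC(=O)[C@@H]1C(C)=CC=C2C(C)(C)CCC(=O)[C@]12C
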